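**Retrosynthetic overview**
- The oxirane is made last from the C10 vinyl group, with the neighbouring 2-formylvinyl group relaying the oxygen; the enal comes from SeO2 oxidation of a C5 isopropenyl group.
- The 6β-OH and the 9α-ester come from two substrate-controlled ketone reductions and one acylation; C5 is corrected by epimerisation next to the C6 ketone.
- The vinyl (C10) and isopropenyl (C5) groups come from thermal opening of a bicyclo[2.2.0]hexane, itself made by the key enone–cyclobutene [2+2] photocycloaddition (bonds C10–C1 and C5–C4).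
- The photo-substrate (C9 enone, C6 ketal, trans α-methylene lactone) comes from (S)-carvone by α'-hydroxylation, allylic oxidation/lactonisation, γ-C–H oxidation and mono-ketalisation.
- Ring order: cyclohexane (bought in carvone) → γ-lactone → dioxolane (temporary) → two cyclobutanes (formed by light, opened by heat) → oxirane. Chirality comes only from (S)-carvone and (S)-2-methylbutanoic acid.

Assumption: 1-methylcyclobutene is bought as a catalogue reagent. Names use elemane numbering: ring C5–C10; C14 = 10-CH3; C1=C2 on C10; C4(=C3)(C15) on C5; lactone C11(=C13)–C12(=O)–O–C8; β = face of the 10-CH3, α = the opposite face.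

**Route**

Step 1
Reactants: 1 (S)-(+)-carvone
Product: 3 (5R,6R)-6-hydroxycarvone (trans ketol; 8α-OH), via TMS dienol ether 2 (not isolated)
Conditions: LDA, TMSCl, THF, −78 °C; then mCPBA, NaHCO3, CH2Cl2, −20 °C; then 1 M HCl, THF, 0 °C
Reagents that add atoms: mCPBA, OOC(=O)c1cccc(Cl)c1
Why: Rubottom oxidation of the kinetic cross-conjugated silyl dienol ether; the peracid attacks C8 anti to the adjacent isopropenyl group, and C8 can also equilibrate to this diequatorial trans ketol, so C8 is set by the carvone stereocentre.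

Step 2
Reactants: 3 (5R,6R)-6-hydroxycarvone
Product: 4 (5R,6R)-6-hydroxy-5-(3-hydroxyprop-1-en-2-yl)-2-methylcyclohex-2-en-1-one
Conditions: SeO2 (0.3 equiv), t-BuOOH (2.5 equiv), CH2Cl2, 25 °C
Reagents that add atoms: tert-butyl hydroperoxide, CC(C)(C)OO
Why: SeO2/TBHP allylic oxidation (ene reaction then [2,3]-shift) occurs at the CH3 of the only electron-rich alkene, the isopropenyl group, while the enone alkene is inert; no stereocentre is formed.

Step 3
Reactants: 4 the allylic diol
Product: 6 (3aR,7aR)-6-methyl-3-methylidene-3a,4-dihydro-1-benzofuran-2,7(3H,7aH)-dione (trans α-methylene lactone enone), via lactol 5 (not isolated)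
Conditions: MnO2 (15 equiv), CH2Cl2, 25 °C
Reagents that add atoms: none
Why: MnO2 oxidative lactonisation of a 2-methylene-1,4-diol (allylic alcohol → enal → lactol with the 8α-OH → lactone) closes the trans-fused lactone without touching C7 or C8.

Step 4
Reactants: 6 the lactone enone
Product: 7 (3aR,7aR)-6-methyl-3-methylidene-3a,7a-dihydro-1-benzofuran-2,4,7(3H)-trione (ene-dione)
Conditions: Rh2(cap)4 (1 mol %), t-BuOOH (70% aq., 5 equiv), NaHCO3, ClCH2CH2Cl, 40 °C
Reagents that add atoms: tert-butyl hydroperoxide, CC(C)(C)OO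
Why: dirhodium caprolactamate/TBHP allylic C–H oxidation (tert-butylperoxyl radical chain) converts the γ-CH2 (C6) of the enone into a ketone; conditions are kept near neutral because 7 is a hydroquinone tautomer.

Step 5
Reactants: 7 the ene-dione
Product: 8 the C6 ethylene ketal of 7 (C9 enone retained)
Conditions: 1,2-bis(trimethylsilyloxy)ethane (1.2 equiv), TMSOTf (5 mol %), CH2Cl2, −78 °C
Reagents that add atoms: 1,2-bis(trimethylsilyloxy)ethane, C[Si](C)(C)OCCO[Si](C)(C)C
Why: Noyori ketalisation takes the C6 carbonyl because the C9 carbonyl is deactivated by the α-acyloxy group (O8) and hindered by the α-methyl; the aprotic low-temperature conditions avoid aromatisation.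

Step 6
Reactants: 8 the ketal enone; 9 1-methylcyclobutene
Product: 10 the cis-anti-cis photoadduct (cyclobutane C5–C10–C1–C4 on the α-face)
Conditions: hν (366 nm, Pyrex), 9 (10 equiv), CH2Cl2, −40 °C
Reagents that add atoms: none
Why: enone–alkene [2+2] photocycloaddition, setting C10 and the provisional C5 centre.
- Regiochemistry: head-to-tail, with the methyl-bearing cyclobutene carbon bonding to the β-carbon C5, which avoids two adjacent quaternary carbons.
- Face: bonding at C5 is axial from the α-face, anti to the pseudoaxial β-oxygen of the ketal and trans to the C7 substituent.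
- Result: cis ring closure puts C10–C1 on the α-face and leaves the 10-CH3 β.

Step 7
Reactants: 10 the photoadduct ketone
Product: 11 the 9α-alcohol of the photoadduct
Conditions: NaBH4, CeCl3·7H2O, MeOH, −78 → −40 °C
Reagents that add atoms: none
Why: Luche reduction; the axial (α) trajectory at C9 is blocked by the syn-axial C5–C4 bond and the C10–C1 bond of the cyclobutane, so hydride enters from the β side and gives the axial 9α-OH; the methylene lactone is not reduced.

Step 8
Reactants: 11 the photoadduct alcohol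
Product: 12 6,6-ethylenedioxy-9α-hydroxy-5-epi-elema-1,3,11(13)-trien-8α,12-olide (vinyl α on C10; isopropenyl α-axial on C5)
Conditions: PhMe (0.01 M), BHT, sealed tube, 190 °C, 3 h
Reagents that add atoms: none
Why: thermal cycloreversion of the bicyclo[2.2.0]hexane ("photothermal olefin metathesis"); C1–C4 and C2–C3 break through the 1,4-diyl (or the cis,trans-cyclodecadiene and its Cope rearrangement), giving the cis-dialkenylcyclohexane with C5 and C10 unchanged.

Step 9
Reactants: 12 the ketal
Product: 14 9α-hydroxy-6-oxo-elema-1,3,11(13)-trien-8α,12-olide (5α-H; isopropenyl β-equatorial), via 5-epi ketone 13 (not isolated)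
Conditions: TsOH·H2O (0.2 equiv), acetone–H2O (10:1), 45 °C
Reagents that add atoms: water, O
Why: acid-catalysed ketal hydrolysis frees the C6 ketone, and enolisation towards C5 then moves the axial isopropenyl group (syn-diaxial to the 9α-OH) to the equatorial β position under thermodynamic control.

Step 10
Reactants: 14 the hydroxy ketone; 15 (S)-2-methylbutanoic acid
Product: 16 9α-[(S)-2-methylbutanoyloxy]-6-oxo-elema-1,3,11(13)-trien-8α,12-olide
Conditions: 15 (1.5 equiv), DIC, DMAP, CH2Cl2, 0 → 25 °C
Reagents that add atoms: none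
Why: Steglich esterification of the only free hydroxyl, now without a 1,3-diaxial partner; the acid stereocentre is bought and is not enolised under these conditions.

Step 11
Reactants: 16 the keto ester
Product: 17 6β-hydroxy-9α-[(S)-2-methylbutanoyloxy]elema-1,3,11(13)-trien-8α,12-olide
Conditions: NaBH4, CeCl3·7H2O, MeOH, −40 °C
Reagents that add atoms: none
Why: Luche reduction; axial attack at C6 is blocked by the syn-axial 10β-CH3, so hydride adds equatorially from the α-face and gives the axial 6β-OH.

Step 12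
Reactants: 17 the 6β-alcohol
Product: 18 6β-hydroxy-9α-[(S)-2-methylbutanoyloxy]-15-oxo-elema-1,3,11(13)-trien-8α,12-olide
Conditions: SeO2 (1.5 equiv), 1,4-dioxane, 70 °C
Reagents that add atoms: selenium dioxide, O=[Se]=O
Why: Riley-type SeO2 allylic oxidation turns the CH3 of the only electron-rich 1,1-disubstituted alkene (the C5 isopropenyl) into the 2-substituted acrolein; the vinyl group has no allylic hydrogen and the acrylate is electron-poor.

Step 13
Reactants: 18 the hydroxy enal
Product: 20 the target (1R)-1,2-epoxide, via iodo-lactol 19 (not isolated)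
Conditions: NIS (1.3 equiv), NaHCO3, MeCN–H2O (5:1), 0 °C; then K2CO3 (2 equiv), 0 → 25 °C
Reagents that add atoms: water, O
Why: Proposed new method: formyl-relayed epoxidation, in which the iodonium ion of the vinyl group is opened at C1 (6-exo) by the C15 carbonyl oxygen through a trans-fused chair oxane with CH2I equatorial, water traps the oxocarbenium ion as lactol 19, and carbonate then opens the lactol and closes the oxirane by O1 attack on C2, so oxygen arrives on the hindered C5-side face of the vinyl group and sets 1R; the closest known reactions are iodolactonisation or iodo-acetalisation with carbonyl participation and the iodolactone-to-epoxy-ester conversion.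

**Compound list**
1 | (S)-(+)-carvone | O=C1C[C@@H](C(C)=C)CC=C1C | starting material
2 | (S)-trimethyl{[6-methyl-3-(prop-1-en-2-yl)cyclohexa-1,5-dien-1-yl]oxy}silane | C[Si](C)(C)OC1=C[C@@H](C(C)=C)CC=C1C | intermediate (not isolated)
3 | (5R,6R)-6-hydroxy-2-methyl-5-(prop-1-en-2-yl)cyclohex-2-en-1-one | O=C1[C@H](O)[C@@H](C(C)=C)CC=C1C | intermediate
4 | (5R,6R)-6-hydroxy-5-(3-hydroxyprop-1-en-2-yl)-2-methylcyclohex-2-en-1-one | O=C1[C@H](O)[C@@H](C(=C)CO)CC=C1C | intermediate
5 | (3aR,7aR)-2-hydroxy-6-methyl-3-methylidene-3,3a,4,7a-tetrahydro-1-benzofuran-7(2H)-one (lactol, anomers) | C=C1C(O)O[C@@H]2[C@@H]1CC=C(C)C2=O | intermediate (not isolated)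
6 | (3aR,7aR)-6-methyl-3-methylidene-3a,4-dihydro-1-benzofuran-2,7(3H,7aH)-dione | C=C1C(=O)O[C@@H]2[C@@H]1CC=C(C)C2=O | intermediate
7 | (3aR,7aR)-6-methyl-3-methylidene-3a,7a-dihydro-1-benzofuran-2,4,7(3H)-trione | C=C1C(=O)O[C@@H]2[C@@H]1C(=O)C=C(C)C2=O | intermediate
8 | (3aR,7aR)-6-methyl-3-methylidene-3a,7a-dihydro-3H-spiro[1-benzofuran-4,2'-[1,3]dioxolane]-2,7-dione | C=C1C(=O)O[C@@H]2[C@@H]1C3(OCCO3)C=C(C)C2=O | intermediate
9 | 1-methylcyclobut-1-ene | CC1=CCC1 | starting material
10 | cis-anti-cis photoadduct: C6 dioxolane, C9 ketone, 8α,12-lactone; cyclobutane C5–C10–C1–C4 on the α-face (10-CH3 and 5-H β), CH3 on C4, second cyclobutane C1–C2–C3–C4 anti to the six-membered ring | C=C1C(=O)O[C@@H]2[C@@H]1C3(OCCO3)[C@H]([C@@]4(C)CC[C@H]45)[C@@]5(C)C2=O | intermediate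
11 | 9α-alcohol of 10 | C=C1C(=O)O[C@@H]2[C@@H]1C3(OCCO3)[C@H]([C@@]4(C)CC[C@H]45)[C@@]5(C)[C@@H]2O | intermediate
12 | 6,6-ethylenedioxy-9α-hydroxy-5-epi-elema-1,3,11(13)-trien-8α,12-olide (5β-H, 10β-CH3) | C=C1C(=O)O[C@@H]2[C@@H]1C3(OCCO3)[C@H](C(C)=C)[C@](C)(C=C)[C@@H]2O | intermediate
13 | 9α-hydroxy-6-oxo-5-epi-elema-1,3,11(13)-trien-8α,12-olide | C=C1C(=O)O[C@@H]2[C@@H]1C(=O)[C@H](C(C)=C)[C@](C)(C=C)[C@@H]2O | intermediate (not isolated)
14 | 9α-hydroxy-6-oxo-elema-1,3,11(13)-trien-8α,12-olide (5α-H, 7α-H, 10β-CH3) | C=C1C(=O)O[C@@H]2[C@@H]1C(=O)[C@@H](C(C)=C)[C@](C)(C=C)[C@@H]2O | intermediate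
15 | (S)-2-methylbutanoic acid | CC[C@H](C)C(=O)O | starting material
16 | 9α-[(S)-2-methylbutanoyloxy]-6-oxo-elema-1,3,11(13)-trien-8α,12-olide | C=C1C(=O)O[C@@H]2[C@@H]1C(=O)[C@@H](C(C)=C)[C@](C)(C=C)[C@@H]2OC(=O)[C@@H](C)CC | intermediate
17 | 6β-hydroxy-9α-[(S)-2-methylbutanoyloxy]elema-1,3,11(13)-trien-8α,12-olide | C=C1C(=O)O[C@@H]2[C@@H]1[C@@H](O)[C@@H](C(C)=C)[C@](C)(C=C)[C@@H]2OC(=O)[C@@H](C)CC | intermediate
18 | 6β-hydroxy-9α-[(S)-2-methylbutanoyloxy]-15-oxo-elema-1,3,11(13)-trien-8α,12-olide | C=C1C(=O)O[C@@H]2[C@@H]1[C@@H](O)[C@@H](C(=C)C=O)[C@](C)(C=C)[C@@H]2OC(=O)[C@@H](C)CC | intermediate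
19 | iodo-lactol: O1 bridges C1 and C15 (2-hydroxy-3-methylidene-oxane trans-fused at C5–C10), CH2I on C1, C15 anomers | C=C1C(=O)O[C@@H]2[C@@H]1[C@@H](O)[C@H]3C(=C)C(O)O[C@@H](CI)[C@]3(C)[C@@H]2OC(=O)[C@@H](C)CC | intermediate (not isolated)
20 | (1R,5R,6S,7S,8R,9S,10R)-1,2-epoxy-6β-hydroxy-9α-[(S)-2-methylbutanoyloxy]-15-oxo-elema-3,11(13)-dien-8α,12-olide | C=C1C(=O)O[C@@H]2[C@@H]1[C@@H](O)[C@@H](C(=C)C=O)[C@](C)([C@@H]1CO1)[C@@H]2OC(=O)[C@@H](C)CC | target

**Step count**
Total steps: 13. Longest linear sequence: 13 steps (1 → 20).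

**Three steps most likely to fail**

Step 4. The ene-dione 7 is a hydroquinone tautomer and may aromatise, and other allylic C–H bonds may compete. The fallback sets out from 6 and comes back at 7. Wohl–Ziegler bromination of 6 (NBS, AIBN, PhCF3, 80 °C) at the γ-CH2 gives the 6-bromo enone F1. Kornblum oxidation (DMSO, NaHCO3, 25 °C) then converts F1 into 7, so the radical C–H oxygenation is replaced by a halide-to-ketone sequence.

Step 8. At 190 °C the cis-dialkenylcyclohexane can enter Cope/retro-Cope equilibria and lose the C5/C10 configuration, and the 9α-OH/5α-isopropenyl syn-diaxial strain may divert the fragmentation. The fallback sets out from 10 and comes back at 12. The ketone 10 itself is thermolysed (PhMe, 180 °C), where the carbonyl conjugates the transient cyclodecadienone, to give the 9-oxo-5-epi-elematriene ketal F2. Luche reduction of F2 then gives 12, because the axial 5α-isopropenyl group shields the α-face and hydride again delivers the 9α-alcohol.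

Step 13 (the new step). The ester carbonyl at O9 or external water could open the iodonium ion instead of the formyl oxygen, which would erode or invert C1. The fallback sets out from 18 and comes back at 20. It is direct epoxidation with mCPBA/NaHCO3 (CH2Cl2, 0 °C) or DMDO, which touches only the electron-rich vinyl group. This is known chemistry without the relay, so the (1S)-epoxide epimer F3 is expected alongside 20, and 20 is separated by HPLC.

Further compounds
F1 | step 4 | (3aR,7aR)-4-bromo-6-methyl-3-methylidene-3a,4-dihydro-1-benzofuran-2,7(3H,7aH)-dione (C6 bromide, epimers) | C=C1C(=O)O[C@@H]2[C@@H]1C(Br)C=C(C)C2=O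
F2 | step 8 | 6,6-ethylenedioxy-9-oxo-5-epi-elema-1,3,11(13)-trien-8α,12-olide | C=C1C(=O)O[C@@H]2[C@@H]1C3(OCCO3)[C@H](C(C)=C)[C@](C)(C=C)C2=O
F3 | step 13 | (1S)-epimer of the target epoxide | C=C1C(=O)O[C@@H]2[C@@H]1[C@@H](O)[C@@H](C(=C)C=O)[C@](C)([C@H]1CO1)[C@@H]2OC(=O)[C@@H](C)CC
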